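The route rests on disconnecting the C-3–C-4 bond of ring C of the lower flavan-3,4-diol unit (O-1, C-2, C-3, C-4, C-4a, C-8a), whose two adjacent carbinol carbons mark it as a pinacol retron. A titanocene-mediated reductive cyclisation of a dialdehyde closes this pyran ring and sets both hydroxyl-bearing stereocentres trans in one operation, so the acid-labile benzylic 4-hydroxyl appears only after the interflavanyl bond is in place. The precursor is the benzyl-protected upper 4-arylflavan whose lower aryl ring carries a formyl group (future C-4) ortho to an (R)-configured aryloxy(aryl)acetaldehyde ether (future O-1, C-2, C-3).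

Key step: step 16

Remark on the chemistry: 4-(benzyloxy)phenylmagnesium bromide is taken as the commercial THF solution. The (S,S)-configured ruthenium catalyst is assumed to give the (R)-mandelate, the sense known for benzil and aryl ketones; this would be confirmed by polarimetry before use. "Fl" below means the upper flavanyl group (2S,3R)-3,7,8-tris(benzyloxy)-2-[4-(benzyloxy)phenyl]chroman-4-yl, with the 2,3-trans-3,4-trans arrangement of the target.

Step 1
Reactants: 1 2,3,4-trihydroxybenzaldehyde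
Product: 2 3,4-bis(benzyloxy)-2-hydroxybenzaldehyde
Conditions: BnBr (2.05 equiv), K2CO3 (2.1 equiv), DMF, 0 °C to rt
Reagents that add atoms: benzyl bromide, BrCc1ccccc1
Why: Williamson etherification in which the 2-hydroxyl, held in a hydrogen bond to the formyl group, is the least nucleophilic, so two equivalents of benzyl bromide should alkylate O-4 and O-3 only.

Step 2
Reactants: 2 3,4-bis(benzyloxy)-2-hydroxybenzaldehyde
Product: 3 2-[3,4-bis(benzyloxy)-2-hydroxyphenyl]-1,3-dithiane
Conditions: HS(CH2)3SH, BF3·OEt2 (cat.), CH2Cl2, 0 °C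
Reagents that add atoms: propane-1,3-dithiol, SCCCS
Why: Lewis-acid dithioacetalisation masks the electron-withdrawing formyl group, so the ring stays nucleophilic for step 11 and the position ortho to the phenol stays blocked.

Step 3
Reactants: 4 [4-(benzyloxy)phenyl]magnesium bromide; 5 dimethyl oxalate
Product: 6 methyl 2-[4-(benzyloxy)phenyl]-2-oxoacetate
Conditions: 4 added to 5 (3 equiv), THF, −78 °C; then dilute HCl
Reagents that add atoms: none
Why: Grignard acylation of an oxalate diester, which should stop at the α-keto ester because the tetrahedral magnesium adduct persists at low temperature and the oxalate is in excess.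

Step 4
Reactants: 6 methyl 2-[4-(benzyloxy)phenyl]-2-oxoacetate
Product: 7 methyl (R)-2-[4-(benzyloxy)phenyl]-2-hydroxyacetate
Conditions: RuCl[(S,S)-TsDPEN](p-cymene) (1 mol %), HCO2H/Et3N 5:2, CH2Cl2, rt
Reagents that add atoms: none
Why: Noyori asymmetric transfer hydrogenation, in which the arene–aryl contact of the catalyst fixes the face of hydride delivery to the aryl ketone and so sets the carbinol centre as R.

Step 5
Reactants: 6 methyl 2-[4-(benzyloxy)phenyl]-2-oxoacetate
Product: 8 methyl (S)-2-[4-(benzyloxy)phenyl]-2-hydroxyacetate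
Conditions: RuCl[(R,R)-TsDPEN](p-cymene) (1 mol %), HCO2H/Et3N 5:2, CH2Cl2, rt
Reagents that add atoms: none
Why: the same Noyori transfer hydrogenation with the mirror-image catalyst should set the carbinol centre as S.

Step 6
Reactants: 2 3,4-bis(benzyloxy)-2-hydroxybenzaldehyde; 7 methyl (R)-2-[4-(benzyloxy)phenyl]-2-hydroxyacetate
Product: 9 methyl (S)-2-[2,3-bis(benzyloxy)-6-formylphenoxy]-2-[4-(benzyloxy)phenyl]acetate
Conditions: PPh3, DIAD, THF, 0 °C to rt
Reagents that add atoms: none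
Why: Mitsunobu etherification in which the acidic salicylaldehyde phenol displaces the oxyphosphonium group of the secondary alcohol by SN2 with inversion, so the (R)-carbinol should become the (S)-aryl ether that is C-2 of the upper unit.

Step 7
Reactants: 9 methyl (S)-2-[2,3-bis(benzyloxy)-6-formylphenoxy]-2-[4-(benzyloxy)phenyl]acetate
Product: 10 (S)-2-[2,3-bis(benzyloxy)-6-(hydroxymethyl)phenoxy]-2-[4-(benzyloxy)phenyl]ethan-1-ol
Conditions: LiBH4, THF, 0 °C to rt; then water
Reagents that add atoms: none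
Why: hydride reduction of the ester and the aryl aldehyde to the two primary alcohols, which removes the acidic α-ester proton and leaves the stereocentre untouched.

Step 8
Reactants: 10 (S)-2-[2,3-bis(benzyloxy)-6-(hydroxymethyl)phenoxy]-2-[4-(benzyloxy)phenyl]ethan-1-ol
Product: 11 3,4-bis(benzyloxy)-2-{(S)-1-[4-(benzyloxy)phenyl]-2-oxoethoxy}benzaldehyde
Conditions: Dess–Martin periodinane (2.5 equiv), NaHCO3, CH2Cl2, 0 °C; used crude at once
Reagents that add atoms: none
Why: Dess–Martin oxidation of both primary alcohols under buffered, base-free conditions should give the dialdehyde without epimerising the α-aryloxy aldehyde.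

Step 9
Reactants: 11 3,4-bis(benzyloxy)-2-{(S)-1-[4-(benzyloxy)phenyl]-2-oxoethoxy}benzaldehyde
Product: 12 (2S,3R,4S)-7,8-bis(benzyloxy)-2-[4-(benzyloxy)phenyl]chromane-3,4-diol
Conditions: Cp2TiPh (3 equiv; from Cp2TiCl2, i-PrMgCl, then PhMgBr), THF, slow addition of 11, −78 to 0 °C; then cold 0.5 M HCl
Reagents that add atoms: none
Why: titanocene-mediated intramolecular pinacol coupling of a 1,6-dialdehyde, the reaction of step 16 on the simpler substrate, in which O-3 should settle trans to the pseudo-equatorial C-2 aryl group and the two titanium-bound oxygens trans to each other; only the C-2/C-3 relationship matters because C-4 is ionised in step 11.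

Step 10
Reactants: 12 (2S,3R,4S)-7,8-bis(benzyloxy)-2-[4-(benzyloxy)phenyl]chromane-3,4-diol
Product: 13 (2S,3R,4S)-3,4,7,8-tetrakis(benzyloxy)-2-[4-(benzyloxy)phenyl]chromane
Conditions: NaH, BnBr, DMF, 0 °C to rt
Reagents that add atoms: benzyl bromide, BrCc1ccccc1
Why: Williamson benzylation of both alkoxides, which protects O-3 to the end and turns O-4 into a leaving group at the benzylic carbon activated by O-1 and the 7-benzyloxy group.

Step 11
Reactants: 13 (2S,3R,4S)-3,4,7,8-tetrakis(benzyloxy)-2-[4-(benzyloxy)phenyl]chromane; 3 2-[3,4-bis(benzyloxy)-2-hydroxyphenyl]-1,3-dithiane (2.5 equiv)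
Product: 14 2,3-bis(benzyloxy)-6-(1,3-dithian-2-yl)-4-Fl-phenol
Conditions: BF3·OEt2, CH2Cl2, −40 to 0 °C
Reagents that add atoms: none
Why: Friedel–Crafts arylation of a flavan-4-yl cation (the proanthocyanidin-type coupling), in which phenol 3 reacts through its only activated free position, para to the hydroxyl, and approaches anti to the 3-benzyloxy group, which should set C-4 of the upper unit 3,4-trans.

Step 12
Reactants: 14 2,3-bis(benzyloxy)-6-(1,3-dithian-2-yl)-4-Fl-phenol
Product: 15 3,4-bis(benzyloxy)-5-Fl-2-hydroxybenzaldehyde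
Conditions: MeI, CaCO3, MeCN/H2O 9:1, 45 °C
Reagents that add atoms: water, O
Why: alkylative hydrolysis of the dithiane (S-methylation, then hydrolysis of the thionium ion stabilised by the para benzyloxy group) should free the aldehyde under near-neutral conditions that spare the phenol and the benzyl ethers.

Step 13
Reactants: 15 3,4-bis(benzyloxy)-5-Fl-2-hydroxybenzaldehyde; 8 methyl (S)-2-[4-(benzyloxy)phenyl]-2-hydroxyacetate
Product: 16 methyl (R)-2-[2,3-bis(benzyloxy)-6-formyl-4-Fl-phenoxy]-2-[4-(benzyloxy)phenyl]acetate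
Conditions: PPh3, DIAD, THF/toluene, 0 °C to rt
Reagents that add atoms: none
Why: Mitsunobu etherification as in step 6 with the enantiomeric alcohol, where SN2 inversion should give the (R)-aryl ether that is C-2 of the lower unit; any epimer is a diastereomer and can be removed by chromatography.

Step 14
Reactants: 16 methyl (R)-2-[2,3-bis(benzyloxy)-6-formyl-4-Fl-phenoxy]-2-[4-(benzyloxy)phenyl]acetate
Product: 17 (R)-2-[2,3-bis(benzyloxy)-6-(hydroxymethyl)-4-Fl-phenoxy]-2-[4-(benzyloxy)phenyl]ethan-1-ol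
Conditions: LiBH4, THF, 0 °C to rt; then water
Reagents that add atoms: none
Why: hydride reduction of the ester and the aryl aldehyde as in step 7, with benzyl ethers and all stereocentres untouched.

Step 15
Reactants: 17 (R)-2-[2,3-bis(benzyloxy)-6-(hydroxymethyl)-4-Fl-phenoxy]-2-[4-(benzyloxy)phenyl]ethan-1-ol
Product: 18 3,4-bis(benzyloxy)-2-{(R)-1-[4-(benzyloxy)phenyl]-2-oxoethoxy}-5-Fl-benzaldehyde
Conditions: Dess–Martin periodinane (2.5 equiv), NaHCO3, CH2Cl2, 0 °C; used crude at once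
Reagents that add atoms: none
Why: Dess–Martin oxidation of the two primary alcohols as in step 8; no other free hydroxyl is present, and the buffered, base-free medium should keep the α-aryloxy aldehyde configurationally intact.

Step 16
Reactants: 18 3,4-bis(benzyloxy)-2-{(R)-1-[4-(benzyloxy)phenyl]-2-oxoethoxy}-5-Fl-benzaldehyde
Product: 19 (2R,3S,4R)-7,8-bis(benzyloxy)-2-[4-(benzyloxy)phenyl]-6-Fl-chromane-3,4-diol
Conditions: Cp2TiPh (3 equiv; from Cp2TiCl2, i-PrMgCl, then PhMgBr), THF, slow addition of 18 (final 0.005 M), −78 to −20 °C; then cold 0.5 M HCl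
Reagents that add atoms: none
Why: Two equivalents of Cp2TiPh (trivalent titanium) give one electron each: the aromatic aldehyde is reduced first to a titanium-bound benzylic ketyl radical, which adds to the carbonyl carbon of the titanium-coordinated aliphatic aldehyde while the second titanium centre takes up the oxygen, so the C-3–C-4 bond forms without a free aliphatic ketyl that could expel the aryloxide. The closest known reaction type is the titanocene-mediated intramolecular pinacol coupling of 1,6-dialdehydes to trans-cycloalkane-1,2-diols. Ring C of the lower unit closes in a 6-exo-trig mode, with attack on the carbonyl carbon and its oxygen outside the ring. C-3 is controlled by the C-2 stereocentre: in the half-chair transition state the 4-benzyloxyphenyl group lies pseudo-equatorial and the C-3 carbonyl points away from the C-2–O-1 dipole, which places O-3 trans to the aryl group; C-4 is controlled by the two bulky Cp2(Ph)Ti–O groups, which avoid each other and end up trans. The step needs the all-trans diastereomer (not the cis diol that chelating reductants give), ring closure over intermolecular coupling, and an unchanged α-aryloxy stereocentre; the bulky non-chelating reagent, high dilution and the cold, base-free medium are meant to secure these in turn. The upper unit is too remote to bias the closure, so the outcome should follow that of step 9.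

Step 17
Reactants: 19 (2R,3S,4R)-7,8-bis(benzyloxy)-2-[4-(benzyloxy)phenyl]-6-Fl-chromane-3,4-diol
Product: 20 (2R,3S,4R)-2-(4-hydroxyphenyl)-6-[(2S,3R,4S)-3,7,8-trihydroxy-2-(4-hydroxyphenyl)chroman-4-yl]chromane-3,4,7,8-tetrol
Conditions: H2 (1 atm), Pd(OH)2/C, THF/MeOH 1:1, rt; filtration under argon, Sephadex LH-20
Reagents that add atoms: none
Why: catalytic hydrogenolysis of the seven benzyl ethers under neutral conditions, where benzyl ether cleavage should be much faster than loss of the benzylic 4-hydroxyl or opening of the C-2–O-1 bonds.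

Compound list
1 | 2,3,4-trihydroxybenzaldehyde | O=Cc1ccc(O)c(O)c1O | starting material
2 | 3,4-bis(benzyloxy)-2-hydroxybenzaldehyde | O=Cc1ccc(OCc2ccccc2)c(OCc2ccccc2)c1O | intermediate
3 | 2-[3,4-bis(benzyloxy)-2-hydroxyphenyl]-1,3-dithiane | Oc1c(C2SCCCS2)ccc(OCc2ccccc2)c1OCc1ccccc1 | intermediate
4 | [4-(benzyloxy)phenyl]magnesium bromide (THF solution) | Br[Mg]c1ccc(OCc2ccccc2)cc1 | starting material
5 | dimethyl oxalate | COC(=O)C(=O)OC | starting material
6 | methyl 2-[4-(benzyloxy)phenyl]-2-oxoacetate | COC(=O)C(=O)c1ccc(OCc2ccccc2)cc1 | intermediate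
7 | methyl (R)-2-[4-(benzyloxy)phenyl]-2-hydroxyacetate | COC(=O)[C@H](O)c1ccc(OCc2ccccc2)cc1 | intermediate
8 | methyl (S)-2-[4-(benzyloxy)phenyl]-2-hydroxyacetate | COC(=O)[C@@H](O)c1ccc(OCc2ccccc2)cc1 | intermediate
9 | methyl (S)-2-[2,3-bis(benzyloxy)-6-formylphenoxy]-2-[4-(benzyloxy)phenyl]acetate | COC(=O)[C@@H](Oc1c(C=O)ccc(OCc2ccccc2)c1OCc1ccccc1)c1ccc(OCc2ccccc2)cc1 | intermediate
10 | (S)-2-[2,3-bis(benzyloxy)-6-(hydroxymethyl)phenoxy]-2-[4-(benzyloxy)phenyl]ethan-1-ol | OC[C@@H](Oc1c(CO)ccc(OCc2ccccc2)c1OCc1ccccc1)c1ccc(OCc2ccccc2)cc1 | intermediate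
11 | 3,4-bis(benzyloxy)-2-{(S)-1-[4-(benzyloxy)phenyl]-2-oxoethoxy}benzaldehyde | O=C[C@@H](Oc1c(C=O)ccc(OCc2ccccc2)c1OCc1ccccc1)c1ccc(OCc2ccccc2)cc1 | intermediate
12 | (2S,3R,4S)-7,8-bis(benzyloxy)-2-[4-(benzyloxy)phenyl]chromane-3,4-diol (2,3-trans-3,4-trans) | c1ccccc1COc1ccc([C@@H]2Oc3c(ccc(OCc4ccccc4)c3OCc3ccccc3)[C@H](O)[C@H]2O)cc1 | intermediate
13 | (2S,3R,4S)-3,4,7,8-tetrakis(benzyloxy)-2-[4-(benzyloxy)phenyl]chromane | c1ccccc1COc1ccc([C@@H]2Oc3c(ccc(OCc4ccccc4)c3OCc3ccccc3)[C@H](OCc3ccccc3)[C@H]2OCc2ccccc2)cc1 | intermediate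
14 | 2,3-bis(benzyloxy)-6-(1,3-dithian-2-yl)-4-{(2S,3R)-3,7,8-tris(benzyloxy)-2-[4-(benzyloxy)phenyl]chroman-4-yl}phenol (upper unit 2,3-trans-3,4-trans) | Oc1c(C2SCCCS2)cc([C@H]3c4ccc(OCc5ccccc5)c(OCc5ccccc5)c4O[C@@H](c4ccc(OCc5ccccc5)cc4)[C@@H]3OCc3ccccc3)c(OCc3ccccc3)c1OCc1ccccc1 | intermediate
15 | 3,4-bis(benzyloxy)-2-hydroxy-5-{(2S,3R)-3,7,8-tris(benzyloxy)-2-[4-(benzyloxy)phenyl]chroman-4-yl}benzaldehyde (upper unit 2,3-trans-3,4-trans) | Oc1c(C=O)cc([C@H]3c4ccc(OCc5ccccc5)c(OCc5ccccc5)c4O[C@@H](c4ccc(OCc5ccccc5)cc4)[C@@H]3OCc3ccccc3)c(OCc3ccccc3)c1OCc1ccccc1 | intermediate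
16 | methyl (R)-2-(2,3-bis(benzyloxy)-6-formyl-4-{(2S,3R)-3,7,8-tris(benzyloxy)-2-[4-(benzyloxy)phenyl]chroman-4-yl}phenoxy)-2-[4-(benzyloxy)phenyl]acetate | COC(=O)[C@H](Oc1c(C=O)cc([C@H]3c4ccc(OCc5ccccc5)c(OCc5ccccc5)c4O[C@@H](c4ccc(OCc5ccccc5)cc4)[C@@H]3OCc3ccccc3)c(OCc3ccccc3)c1OCc1ccccc1)c1ccc(OCc2ccccc2)cc1 | intermediate
17 | (R)-2-(2,3-bis(benzyloxy)-6-(hydroxymethyl)-4-{(2S,3R)-3,7,8-tris(benzyloxy)-2-[4-(benzyloxy)phenyl]chroman-4-yl}phenoxy)-2-[4-(benzyloxy)phenyl]ethan-1-ol | OC[C@H](Oc1c(CO)cc([C@H]3c4ccc(OCc5ccccc5)c(OCc5ccccc5)c4O[C@@H](c4ccc(OCc5ccccc5)cc4)[C@@H]3OCc3ccccc3)c(OCc3ccccc3)c1OCc1ccccc1)c1ccc(OCc2ccccc2)cc1 | intermediate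
18 | 3,4-bis(benzyloxy)-2-{(R)-1-[4-(benzyloxy)phenyl]-2-oxoethoxy}-5-{(2S,3R)-3,7,8-tris(benzyloxy)-2-[4-(benzyloxy)phenyl]chroman-4-yl}benzaldehyde | O=C[C@H](Oc1c(C=O)cc([C@H]3c4ccc(OCc5ccccc5)c(OCc5ccccc5)c4O[C@@H](c4ccc(OCc5ccccc5)cc4)[C@@H]3OCc3ccccc3)c(OCc3ccccc3)c1OCc1ccccc1)c1ccc(OCc2ccccc2)cc1 | intermediate
19 | hepta-O-benzyl ether of 20: (2R,3S,4R)-7,8-bis(benzyloxy)-2-[4-(benzyloxy)phenyl]-6-{(2S,3R)-3,7,8-tris(benzyloxy)-2-[4-(benzyloxy)phenyl]chroman-4-yl}chromane-3,4-diol (both units 2,3-trans-3,4-trans) | c1ccccc1COc1ccc([C@H]2Oc3c(cc([C@H]4c5ccc(OCc6ccccc6)c(OCc6ccccc6)c5O[C@@H](c5ccc(OCc6ccccc6)cc5)[C@@H]4OCc4ccccc4)c(OCc4ccccc4)c3OCc3ccccc3)[C@@H](O)[C@@H]2O)cc1 | intermediate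
20 | (2R,3S,4R)-2-(4-hydroxyphenyl)-6-[(2S,3R,4S)-3,7,8-trihydroxy-2-(4-hydroxyphenyl)chroman-4-yl]chromane-3,4,7,8-tetrol | Oc1ccc([C@H]2Oc3c(cc([C@H]4c5ccc(O)c(O)c5O[C@@H](c5ccc(O)cc5)[C@@H]4O)c(O)c3O)[C@@H](O)[C@@H]2O)cc1 | target

Total step count: 17. Longest linear sequence: 14 steps (steps 3, 4, 6 to 17).

Steps most likely to fail

Step 16: the ring closure may give the wrong C-3/C-4 relationship (a cis diol), or the α-aryloxy aldehyde may epimerise before it cyclises. The fallback sets out from 18 and comes back at 19. Dialdehyde 18 would be cyclised with SmI2 (THF, t-BuOH, −78 °C), which holds both oxygens on one samarium centre and is expected to give the 2,3-trans-3,4-cis diol F1. The benzylic 4-hydroxyl of F1 would then be oxidised selectively with MnO2 (CH2Cl2, rt) to the 3-hydroxyflavan-4-one F2. NaBH4 (THF/MeOH, 0 °C) should reduce F2 by axial hydride delivery to the equatorial 4-hydroxyl, as dihydroflavonols are known to do, which gives the 3,4-trans diol 19.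

Step 11: the flavan-4-yl cation may condense with the electron-rich ring A of a second molecule of 13, the 4-benzyl ether may ionise sluggishly, or the arene may add from the wrong face. The fallback sets out from 13 and comes back at 15. Ether 13 would be coupled (BF3·OEt2, CH2Cl2, −40 °C) with an excess of the symmetric and more nucleophilic 2-(benzyloxy)benzene-1,3-diol F3, whose two equivalent activated positions leave no regiochemical choice, to give the 4-arylflavan F4. Magnesium-mediated ortho-formylation (MgCl2, Et3N, paraformaldehyde, MeCN, reflux) can reach only the one free position next to a hydroxyl and should give the dihydroxy aldehyde F5. Benzylation of the non-chelated hydroxyl para to the formyl group of F5 (BnBr, KHCO3, DMF) then gives 15.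

Step 17: hydrogenolysis may also remove the benzylic 4-hydroxyl of the lower unit while the benzyl ethers are cleaved. The fallback sets out from 19 and comes back at 20. Diol 19 would be oxidised with MnO2 (CH2Cl2, rt) to the 3-hydroxyflavan-4-one F2, which has no benzylic alcohol. The seven benzyl ethers of F2 would be removed with H2 and Pd(OH)2/C (EtOAc/MeOH) to give the free hydroxy ketone F6. NaBH4 (MeOH, 0 °C) should then reduce F6 to the 2,3-trans-3,4-trans diol 20, as is known for free dihydroflavonols.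

Further compounds
F1 | step 16 | 3,4-cis diol, the C-4 epimer of 19 in the lower unit (2,3-trans-3,4-cis) | c1ccccc1COc1ccc([C@H]2Oc3c(cc([C@H]4c5ccc(OCc6ccccc6)c(OCc6ccccc6)c5O[C@@H](c5ccc(OCc6ccccc6)cc5)[C@@H]4OCc4ccccc4)c(OCc4ccccc4)c3OCc3ccccc3)[C@H](O)[C@@H]2O)cc1
F2 | step 16 | (2R,3R)-7,8-bis(benzyloxy)-2-[4-(benzyloxy)phenyl]-3-hydroxy-6-{(2S,3R)-3,7,8-tris(benzyloxy)-2-[4-(benzyloxy)phenyl]chroman-4-yl}chroman-4-one | c1ccccc1COc1ccc([C@H]2Oc3c(cc([C@H]4c5ccc(OCc6ccccc6)c(OCc6ccccc6)c5O[C@@H](c5ccc(OCc6ccccc6)cc5)[C@@H]4OCc4ccccc4)c(OCc4ccccc4)c3OCc3ccccc3)C(=O)[C@@H]2O)cc1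
F3 | step 11 | 2-(benzyloxy)benzene-1,3-diol | Oc1cccc(O)c1OCc1ccccc1
F4 | step 11 | 2-(benzyloxy)-4-{(2S,3R)-3,7,8-tris(benzyloxy)-2-[4-(benzyloxy)phenyl]chroman-4-yl}benzene-1,3-diol (upper unit 2,3-trans-3,4-trans) | Oc1ccc([C@H]3c4ccc(OCc5ccccc5)c(OCc5ccccc5)c4O[C@@H](c4ccc(OCc5ccccc5)cc4)[C@@H]3OCc3ccccc3)c(O)c1OCc1ccccc1
F5 | step 11 | 3-(benzyloxy)-2,4-dihydroxy-5-{(2S,3R)-3,7,8-tris(benzyloxy)-2-[4-(benzyloxy)phenyl]chroman-4-yl}benzaldehyde | Oc1c(C=O)cc([C@H]3c4ccc(OCc5ccccc5)c(OCc5ccccc5)c4O[C@@H](c4ccc(OCc5ccccc5)cc4)[C@@H]3OCc3ccccc3)c(O)c1OCc1ccccc1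
F6 | step 17 | (2R,3R)-3,7,8-trihydroxy-2-(4-hydroxyphenyl)-6-[(2S,3R,4S)-3,7,8-trihydroxy-2-(4-hydroxyphenyl)chroman-4-yl]chroman-4-one | Oc1ccc([C@H]2Oc3c(cc([C@H]4c5ccc(O)c(O)c5O[C@@H](c5ccc(O)cc5)[C@@H]4O)c(O)c3O)C(=O)[C@@H]2O)cc1
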